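**Plan**

- Retrosynthesis: after removal of seven benzyl groups the pyran ring is cut at O1–C2 and C3–C4. Ring atoms O1, C8a, C4a and C4 then belong to an o-quinone methide of the phloroglucinol ring, and C2–C3 (catechol ring on C2, acyloxy oxygen on C3) is the double bond of an (E)-2-arylvinyl ester that already carries the whole side chain.
- That enol ester is cut at its vinyl C–O bond (side-chain acid plus trans-styryltrifluoroborate), and the acid at C4–C5 (benzylic chloride plus acetoacetate dianion).
- Forward: side-chain acid (steps 1–4), styrylboron reagent (steps 5–6), union to the E enol ester (step 7), salicyl alcohol (steps 8–9), closure of the pyran ring, the only ring made (step 10), global debenzylation (step 11).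
- Stereochemistry: the side-chain (S) centre comes from Ru–(S)-BINAP hydrogenation of the β-keto ester. The E geometry is taken over from the alkenylboron reagent. The 2,3-trans relation comes from suprafacial addition to the E alkene, and the (2R,3S) sense from a chiral phosphoric acid.

Key step: step 10

Assumption: no close precedent fixes the sense of induction of a chiral phosphoric acid with this dienophile, so the enantiomer of the acid that favours the (2R,3S) adduct in step 10 is to be assigned by a test reaction.

**Route**

Step 1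
Reactants: 1 3,4-bis(benzyloxy)benzyl chloride; 2 methyl acetoacetate
Product: 3 methyl 5-[3,4-bis(benzyloxy)phenyl]-3-oxopentanoate
Conditions: 2 (1.2 equiv), LDA (2.4 equiv), THF, −78 → 0 °C; then 1, 0 °C → rt; aq. NH4Cl
Reagents that add atoms: none
Why: γ-Alkylation of the acetoacetate dianion should take place at its terminal, more basic carbon by SN2 displacement of the reactive benzylic chloride, giving the 5-aryl-3-oxopentanoate directly.

Step 2
Reactants: 3 methyl 5-[3,4-bis(benzyloxy)phenyl]-3-oxopentanoate
Product: 4 methyl (S)-5-[3,4-bis(benzyloxy)phenyl]-3-hydroxypentanoate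
Conditions: H2 (10 bar), RuCl2[(S)-BINAP](DMF)n (1 mol%), MeOH, 50 °C
Reagents that add atoms: none
Why: Noyori asymmetric hydrogenation of the chelating β-keto ester should deliver hydrogen to the ketone face selected by (S)-BINAP, which for a 3-oxoalkanoate with a plain alkyl chain gives the (S)-carbinol, while aryl benzyl ethers are inert to the ruthenium catalyst.

Step 3
Reactants: 4 methyl (S)-5-[3,4-bis(benzyloxy)phenyl]-3-hydroxypentanoate
Product: 5 methyl (S)-3-(benzyloxy)-5-[3,4-bis(benzyloxy)phenyl]pentanoate
Conditions: BnOC(=NH)CCl3 (1.5 equiv), TfOH (5 mol%), CH2Cl2–cyclohexane, 0 °C → rt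
Reagents that add atoms: benzyl 2,2,2-trichloroacetimidate, N=C(OCc1ccccc1)C(Cl)(Cl)Cl
Why: Acid-catalysed O-benzylation with the trichloroacetimidate avoids the basic conditions that would cause retro-aldol cleavage or β-elimination of a β-hydroxy ester, and it leaves the C–O bond of the stereocentre untouched.

Step 4
Reactants: 5 methyl (S)-3-(benzyloxy)-5-[3,4-bis(benzyloxy)phenyl]pentanoate
Product: 6 (S)-3-(benzyloxy)-5-[3,4-bis(benzyloxy)phenyl]pentanoic acid
Conditions: LiOH·H2O (2 equiv), THF–MeOH–H2O, 0 °C → rt; then aq. HCl to pH 3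
Reagents that add atoms: lithium hydroxide, [Li+].[OH-]
Why: Saponification of the methyl ester by acyl–oxygen cleavage should be clean at low temperature, where E1cB loss of benzyl alcohol from the β-benzyloxy carboxylate is slow, and the stereocentre is not involved.

Step 5
Reactants: 7 3,4-bis(benzyloxy)benzaldehyde
Product: 8 (E)-2-{2-[3,4-bis(benzyloxy)phenyl]ethenyl}-4,4,5,5-tetramethyl-1,3,2-dioxaborolane
Conditions: CH2(Bpin)2 (1.2 equiv), LiTMP (1.2 equiv), THF, 0 °C; then 7, −78 °C → rt
Reagents that add atoms: bis[(pinacolato)boryl]methane, CC1(C)OB(CB2OC(C)(C)C(C)(C)O2)OC1(C)C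
Why: In the boron–Wittig olefination the α-boryl carbanion adds to the aromatic aldehyde and syn B–O elimination from the favoured adduct should give the trans alkenylboronate.

Step 6
Reactants: 8 (E)-2-{2-[3,4-bis(benzyloxy)phenyl]ethenyl}-4,4,5,5-tetramethyl-1,3,2-dioxaborolane
Product: 9 potassium (E)-{2-[3,4-bis(benzyloxy)phenyl]ethenyl}trifluoroborate
Conditions: KHF2 (4 equiv), MeOH–H2O, rt
Reagents that add atoms: potassium hydrogen difluoride, F.[F-].[K+]
Why: Ligand exchange at boron from pinacolate to fluoride should give the crystalline trifluoroborate without touching the alkene geometry.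

Step 7
Reactants: 6 (S)-3-(benzyloxy)-5-[3,4-bis(benzyloxy)phenyl]pentanoic acid; 9 potassium (E)-{2-[3,4-bis(benzyloxy)phenyl]ethenyl}trifluoroborate
Product: 10 (E)-2-[3,4-bis(benzyloxy)phenyl]ethenyl (S)-3-(benzyloxy)-5-[3,4-bis(benzyloxy)phenyl]pentanoate
Conditions: 9 (2 equiv), CuBr (10 mol%), DMAP (20 mol%), 4 Å MS, O2 (1 atm), MeCN, 60 °C
Reagents that add atoms: none
Why: Copper-catalysed oxidative C–O coupling of a carboxylic acid with an alkenyltrifluoroborate (Chan–Lam type) proceeds through transmetallation and reductive elimination with retention, so the E geometry of 9 should be carried into the enol ester, which alkyne hydro-acyloxylation (usually Z-selective) would not guarantee.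

Step 8
Reactants: 11 3,5-bis(benzyloxy)phenol
Product: 12 2-hydroxy-4,6-bis(benzyloxy)benzaldehyde
Conditions: (CH2O)n (6 equiv), MgCl2 (1.5 equiv), Et3N (3.75 equiv), MeCN, reflux; aq. HCl work-up
Reagents that add atoms: formaldehyde (as paraformaldehyde), C=O
Why: In the Casnati–Skattebøl ortho-formylation the magnesium phenoxide directs hydroxymethylation to a position next to the OH (the two are equivalent, the para position is not attacked) and a second formaldehyde oxidises the magnesium-bound benzylic alkoxide by hydride transfer.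

Step 9
Reactants: 12 2-hydroxy-4,6-bis(benzyloxy)benzaldehyde
Product: 13 3,5-bis(benzyloxy)-2-(hydroxymethyl)phenol
Conditions: NaBH4 (1.5 equiv), THF–MeOH, 0 °C; pH 7 phosphate buffer, cold work-up, used at once
Reagents that add atoms: none
Why: Borohydride reduction of the salicylaldehyde should be fast and clean, and the neutral cold work-up is chosen because this electron-rich salicyl alcohol ionises readily under acid or heat.

Step 10
Reactants: 13 3,5-bis(benzyloxy)-2-(hydroxymethyl)phenol; 10 (E)-2-[3,4-bis(benzyloxy)phenyl]ethenyl (S)-3-(benzyloxy)-5-[3,4-bis(benzyloxy)phenyl]pentanoate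
Product: 15 hepta-O-benzylphylloflavan, via o-quinone methide 14 (not isolated)
Conditions: TRIP (10 mol%, the antipode that gives 15), 5 Å MS, PhMe, 0 °C → rt; 13 added slowly to 10 (1.5 equiv, excess recovered)
Reagents that add atoms: none
Why: Proposed new method: the phosphoric acid dehydrates 13 to o-quinone methide 14, an easy ionisation because alkoxy groups stand ortho and para to the benzylic carbon, and holds 14 by a hydrogen bond to its carbonyl oxygen while the acyloxy-bearing alkene carbon of 10 bonds to the exocyclic CH2 (C3–C4) and the methide oxygen bonds to the aryl-bearing carbon (O1–C2). The closest known reaction type is the chiral-Brønsted-acid-catalysed inverse-electron-demand hetero-Diels–Alder reaction of o-quinone methides from o-hydroxybenzyl alcohols with electron-rich styrenes, enecarbamates or vinyl sulfides; a 2-arylvinyl ester has not served as the 2π partner. The pyran ring closes by a concerted but asynchronous [4+2] cycloaddition (oxadiene 4π plus alkene 2π), whose stepwise limit is a 6-exo-trig capture of the p-alkoxybenzylic cation by the phenol oxygen. C2 and C3 should come out trans because both bonds form on one face of the E alkene (in the stepwise limit, opening of the trans-acyloxonium ion by the phenol oxygen leads to the same trans ring), and their (2R,3S) sense is to be set by the catalyst, whose 3,3'-aryl groups are expected to fix both the open face of the bound methide and the endo or exo placement of the catechol ring, since C4 carries no substituent. The step needs regioselectivity, secured by the 3,4-dialkoxyphenyl group that stabilises positive charge at C2 far better than the acyloxy group could at C3, and it needs cycloaddition to outrun Friedel–Crafts attack by the phloroglucinol-type rings, which slow addition of 13 to an excess of 10 is meant to secure. The side-chain centre is too remote to interfere, so a minor (2S,3R) adduct would be a diastereomer that chromatography can remove.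

Step 11
Reactants: 15 hepta-O-benzylphylloflavan
Product: 16 phylloflavan
Conditions: H2 (1 atm), 20% Pd(OH)2/C, THF–MeOH (1:1), rt
Reagents that add atoms: none
Why: Hydrogenolysis over Pearlman's catalyst should cleave the six aryl and one alkyl benzyl ether, as is standard for benzylated catechin esters, while the chroman C2–O1 bond, the ester and all three stereocentres stay untouched.

**Compound list**

1 | 3,4-bis(benzyloxy)benzyl chloride | ClCc1ccc(OCc2ccccc2)c(OCc2ccccc2)c1 | starting material
2 | methyl acetoacetate | COC(=O)CC(C)=O | starting material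
3 | methyl 5-[3,4-bis(benzyloxy)phenyl]-3-oxopentanoate | COC(=O)CC(=O)CCc1ccc(OCc2ccccc2)c(OCc2ccccc2)c1 | intermediate
4 | methyl (S)-5-[3,4-bis(benzyloxy)phenyl]-3-hydroxypentanoate | COC(=O)C[C@@H](O)CCc1ccc(OCc2ccccc2)c(OCc2ccccc2)c1 | intermediate
5 | methyl (S)-3-(benzyloxy)-5-[3,4-bis(benzyloxy)phenyl]pentanoate | COC(=O)C[C@@H](OCc1ccccc1)CCc1ccc(OCc2ccccc2)c(OCc2ccccc2)c1 | intermediate
6 | (S)-3-(benzyloxy)-5-[3,4-bis(benzyloxy)phenyl]pentanoic acid | OC(=O)C[C@@H](OCc1ccccc1)CCc1ccc(OCc2ccccc2)c(OCc2ccccc2)c1 | intermediate
7 | 3,4-bis(benzyloxy)benzaldehyde | O=Cc1ccc(OCc2ccccc2)c(OCc2ccccc2)c1 | starting material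
8 | (E)-2-{2-[3,4-bis(benzyloxy)phenyl]ethenyl}-4,4,5,5-tetramethyl-1,3,2-dioxaborolane | CC1(C)OB(/C=C/c2ccc(OCc3ccccc3)c(OCc3ccccc3)c2)OC1(C)C | intermediate
9 | potassium (E)-{2-[3,4-bis(benzyloxy)phenyl]ethenyl}trifluoroborate | [K+].F[B-](F)(F)/C=C/c1ccc(OCc2ccccc2)c(OCc2ccccc2)c1 | intermediate
10 | (E)-2-[3,4-bis(benzyloxy)phenyl]ethenyl (S)-3-(benzyloxy)-5-[3,4-bis(benzyloxy)phenyl]pentanoate | O=C(C[C@@H](OCc1ccccc1)CCc1ccc(OCc2ccccc2)c(OCc2ccccc2)c1)O/C=C/c1ccc(OCc2ccccc2)c(OCc2ccccc2)c1 | intermediate
11 | 3,5-bis(benzyloxy)phenol | Oc1cc(OCc2ccccc2)cc(OCc2ccccc2)c1 | starting material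
12 | 2-hydroxy-4,6-bis(benzyloxy)benzaldehyde | O=Cc1c(O)cc(OCc2ccccc2)cc1OCc1ccccc1 | intermediate
13 | 3,5-bis(benzyloxy)-2-(hydroxymethyl)phenol | OCc1c(O)cc(OCc2ccccc2)cc1OCc1ccccc1 | intermediate
14 | 3,5-bis(benzyloxy)-6-methylidenecyclohexa-2,4-dien-1-one (o-quinone methide) | C=C1C(=O)C=C(OCc2ccccc2)C=C1OCc1ccccc1 | intermediate (not isolated)
15 | hepta-O-benzylphylloflavan, (2R,3S)-5,7-bis(benzyloxy)-2-[3,4-bis(benzyloxy)phenyl]chroman-3-yl (S)-3-(benzyloxy)-5-[3,4-bis(benzyloxy)phenyl]pentanoate | O=C(C[C@@H](OCc1ccccc1)CCc1ccc(OCc2ccccc2)c(OCc2ccccc2)c1)O[C@H]1Cc2c(OCc3ccccc3)cc(OCc3ccccc3)cc2O[C@@H]1c1ccc(OCc2ccccc2)c(OCc2ccccc2)c1 | intermediate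
16 | phylloflavan, (2R,3S)-2-(3,4-dihydroxyphenyl)-5,7-dihydroxychroman-3-yl (S)-5-(3,4-dihydroxyphenyl)-3-hydroxypentanoate | O=C(C[C@@H](O)CCc1ccc(O)c(O)c1)O[C@H]1Cc2c(O)cc(O)cc2O[C@@H]1c1ccc(O)c(O)c1 | target

**Step count**

Total step count: 11.
Longest linear sequence: 7 steps (steps 1, 2, 3, 4, 7, 10, 11).

**Steps most likely to fail**

Step 10 (proposed new method). The methide may be consumed by Friedel–Crafts alkylation of the electron-rich phloroglucinol ring of 13 or of product 15 faster than it adds to the weakly nucleophilic enol ester, leading to oligomers. The catalyst may also fail to discriminate the alkene faces, because face selection and endo/exo placement must both be controlled. The fallback uses known chemistry and sets out from acid 6. Commercial (+)-catechin is benzylated at its four phenols (BnBr, K2CO3, DMF, 0 °C → rt) to 5,7,3',4'-tetra-O-benzyl-(+)-catechin F1. Its 3-hydroxyl is then acylated with 6 by Steglich esterification (EDC·HCl, DMAP, CH2Cl2, rt). This gives 15, where the route is rejoined before step 11, with C2 and C3 taken from the chiral pool.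

Step 7. Protodeboronation or oxidative homocoupling of the electron-rich styryltrifluoroborate may use up 9 before the C–O bond forms, the E geometry may erode, or DMAP may induce β-elimination of benzyl alcohol from the acyl component. The fallback forms the acyl–oxygen bond instead of the vinyl–oxygen bond and sets out from alkenylboronate 8 and acid 6. Oxidation of 8 (NaBO3·4H2O, THF–H2O, rt) should give 2-[3,4-bis(benzyloxy)phenyl]acetaldehyde F2. Acid 6 is converted with oxalyl chloride (cat. DMF, CH2Cl2, 0 °C) into (S)-3-(benzyloxy)-5-[3,4-bis(benzyloxy)phenyl]pentanoyl chloride F3. The potassium enolate of F2 (KHMDS, THF, −78 °C) is O-acylated with F3. Both geometric isomers are expected, and chromatography separates 10 from (Z)-2-[3,4-bis(benzyloxy)phenyl]ethenyl (S)-3-(benzyloxy)-5-[3,4-bis(benzyloxy)phenyl]pentanoate F4. The route is rejoined at 10.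

Step 9. Traces of acid or warming during work-up and concentration may ionise 13, which then condenses with itself through its nucleophilic ring positions. The fallback reaches 13 by a different construction and sets out from phenol 11, bypassing step 8 as well. Boronic-acid-templated ortho-hydroxymethylation (PhB(OH)2, (CH2O)n, cat. propionic acid, PhMe, reflux with water removal) should give the crystalline, storable 5,7-bis(benzyloxy)-2-phenyl-4H-1,3,2-benzodioxaborinine F5. Transesterification with propane-1,3-diol (PhMe, rt) liberates 13 under neutral conditions as a solution that is dried over sieves and taken into step 10 without concentration. The route is rejoined at 13.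

**Further compounds**

F1 | step 10 | 5,7,3',4'-tetra-O-benzyl-(+)-catechin, (2R,3S)-5,7-bis(benzyloxy)-2-[3,4-bis(benzyloxy)phenyl]chroman-3-ol | O[C@H]1Cc2c(OCc3ccccc3)cc(OCc3ccccc3)cc2O[C@@H]1c1ccc(OCc2ccccc2)c(OCc2ccccc2)c1
F2 | step 7 | 2-[3,4-bis(benzyloxy)phenyl]acetaldehyde | O=CCc1ccc(OCc2ccccc2)c(OCc2ccccc2)c1
F3 | step 7 | (S)-3-(benzyloxy)-5-[3,4-bis(benzyloxy)phenyl]pentanoyl chloride | O=C(Cl)C[C@@H](OCc1ccccc1)CCc1ccc(OCc2ccccc2)c(OCc2ccccc2)c1
F4 | step 7 | (Z)-2-[3,4-bis(benzyloxy)phenyl]ethenyl (S)-3-(benzyloxy)-5-[3,4-bis(benzyloxy)phenyl]pentanoate | O=C(C[C@@H](OCc1ccccc1)CCc1ccc(OCc2ccccc2)c(OCc2ccccc2)c1)O/C=C\c1ccc(OCc2ccccc2)c(OCc2ccccc2)c1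
F5 | step 9 | 5,7-bis(benzyloxy)-2-phenyl-4H-1,3,2-benzodioxaborinine | c1ccc(cc1)B1OCc2c(OCc3ccccc3)cc(OCc3ccccc3)cc2O1
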